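Read each run for its ceiling, the target it is heading for, before anything else.

all flasks: starting material 17 mM

| flask | partner | temperature | remark | time |
|---|---|---|---|---|
| epsilon | 44 mM | 30 °C | run made earlier |  |
| beta | 62 mM | 55 °C | run made earlier |  |
| Sunday's | 50.0 mM |  | at 75 °C throughout | 10 min |
| Friday's | 30.6 mM |  | at 35 °C until 2.0 min, from then on at 75 °C | 10 min |

- epsilon (time / min: target / %): 0.500: 2.5; 0.833: 3.3; 1.33: 4.6; 2.00: 7.2; 3.00: 9.6; 5.00: 14.3; 8.00: 19.3
- beta (time / min: target / %): 0.167: 6.5; 0.333: 10.9; 0.667: 18.9; 1.00: 24.8; 1.33: 28.8; 2.00: 34.3; 3.00: 39.4

(scatter of a reading: 0.3 percentage points)



1. the flask that ends with the higher amount of target, in percent of the starting material charged, or "neither" when 2 percentage points or less lies between them (Sunday's / Friday's / neither)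
2. final target, as a percentage of the starting material charged, in Sunday's
3. final target, as a percentage of the starting material charged, in Friday's

I take three equally spaced readings from each run and treat each step as a steady fraction of the one before, so the steps sum to a ceiling. I also define the even-split level: the c(partner) at which target and the rest take equal shares. The ratio of the two shares, the selectivity factor, is then that level over c(partner). This is my wager: the two runs change temperature and partner together, and I have no test of it from them.

- Epsilon run, 30 °C: ceiling 31.2 %, even-split level 20.0 mM
- Beta run, 55 °C: ceiling 45.3 %, even-split level 51.4 mM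

Both ceilings are readings with scatter, and both stand short of full yield, so I suppose a second path takes the rest of the starting material. Reading down the last column, the level climbs 0.411 powers of ten between the two temperatures. Carrying that line on in logarithms gives 24.1 mM at 35 °C. At 75 °C it gives the even-split level 109 mM.

With partner as charged, the target share is 68.6 % in Sunday's and 78.1 % in Friday's, so I commit to Friday's, by 9.5 percentage points. I leave out the falling partner and Friday's cool stretch.

The forecast differs: it says Sunday's, with 50 % for Sunday's and 36 % for Friday's, on the ground that “The rate of target formation falls much faster”.

Friday's ends at 70.5 % and Sunday's at 60.0 %, a gap of 10 points against my 9.5 points.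

    starting material + partner → target (k = 1.40 M⁻¹ min⁻¹, Ea = 68.0 kJ mol⁻¹)
    starting material + 2 partner → side product (k = 49.0 M⁻² min⁻¹, Ea = 53.0 kJ mol⁻¹)
    (constants at 35 °C)

Sunday's holds 40.0 % of side product at the end. Now take Friday's charged with 120 mM of partner. There 109 mM gives a share of 47.6 %, but the starting material's half-life at 35 °C, from both steps at the charge, is 0.793 min, shorter than the 2.0 min before heating. The level for 35 °C gives 16.7 %, and that flask ends with 25.0 % of target.

The runs were generated by integration for an exercise; scatter was added.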